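**Retrosynthetic overview** (numbering: C1 = lactone carbonyl, C2=C3 = ring alkene, C5 = ring carbinol carbon, C7/C9/C11/C15 = hydroxylated carbons, C26 = methyl end)
1. Enabling feature: in the dihydropyranone ring, the ring oxygen and C2 both sit on C1, and their ring partners C5 and C3 are 1,3-related through C4. The ring is therefore an O–C1–C2 unit nucleophilic at both ends (a phosphonioacetate) plus a C3–C4–C5 unit electrophilic at both ends (an E-enal); inside a six-membered ring only the cis C2=C3 alkene can form.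
2. Target 17 ⇐ acid deprotection of 16 ⇐ amine-catalysed oxa-Michael/intramolecular Wittig [3+3] annulation of enal 13 with the betaine of 14 (forms O–C5 and C2=C3, sets C5).
3. Enal 13 ⇐ cross-metathesis with crotonaldehyde ⇐ 12 ⇐ iridium-catalysed allylation of primary alcohol 9 (sets C7 syn to C9).
4. 9 ⇐ C12–C13 union by cross-metathesis/hydrogenation of vinyl dioxane 6 (from the commercial statin side-chain alcohol 4, which brings C9 and C11 as the syn acetonide) with 3 (same iridium allylation on 1-dodecanol, sets C15).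
5. Rings: the dioxane ring arrives with 4 and is only a protecting ring; the dihydropyranone is the single ring formed (step 10); the dioxane is opened in step 11.

Key step: step 10

Remark: the ligand hand in the two iridium allylations (steps 1 and 7, opposite hands) is assigned from the accepted model for this catalyst class, not from a result; it would be confirmed by Mosher ester analysis and the antipodal ligand used if needed.

**Step 1**
Reactants: 1 dodecan-1-ol
Product: 3 (4S)-pentadec-1-en-4-ol, via dodecanal 2 (not isolated)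
Conditions: allyl acetate (2 equiv), [Ir(cod)Cl]2 (2.5 mol%), (R)-Cl,MeO-BIPHEP (5 mol%), 4-chloro-3-nitrobenzoic acid (10 mol%), Cs2CO3 (20 mol%), THF, 100 °C, sealed tube
Reagents that add atoms: allyl acetate, CC(=O)OCC=C
Why: Iridium-catalysed transfer-hydrogenative carbonyl allylation (Krische allylation): the catalyst dehydrogenates 1 to 2, and the chiral bisphosphine iridium π-allyl C,O-benzoate adds allyl to one aldehyde face through a closed chair transition state, which should set C15 as S under ligand control.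

**Step 2**
Reactants: 4 tert-butyl 2-[(4R,6S)-6-(hydroxymethyl)-2,2-dimethyl-1,3-dioxan-4-yl]acetate
Product: 5 tert-butyl 2-[(4R,6S)-6-formyl-2,2-dimethyl-1,3-dioxan-4-yl]acetate
Conditions: TEMPO (10 mol%), PhI(OAc)2 (1.1 equiv), CH2Cl2, rt
Reagents that add atoms: none
Why: Oxoammonium (TEMPO) oxidation stops at the aldehyde under non-basic conditions, so the α-alkoxy centre, the acetonide and the tert-butyl ester should be untouched.

**Step 3**
Reactants: 5 tert-butyl 2-[(4R,6S)-6-formyl-2,2-dimethyl-1,3-dioxan-4-yl]acetate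
Product: 6 tert-butyl 2-[(4R,6S)-6-ethenyl-2,2-dimethyl-1,3-dioxan-4-yl]acetate
Conditions: Ph3PCH3Br, KOtBu, THF, 0 °C; then 5, −78 to 0 °C
Reagents that add atoms: methyltriphenylphosphonium bromide, C[P+](c1ccccc1)(c1ccccc1)c1ccccc1.[Br-]
Why: Wittig methylenation converts formyl to vinyl; the cis-4,6-disubstituted dioxane is the thermodynamically preferred diastereomer, so the α-centre is not at risk, and the hindered tert-butyl ester is inert to the ylide.

**Step 4**
Reactants: 6 tert-butyl 2-[(4R,6S)-6-ethenyl-2,2-dimethyl-1,3-dioxan-4-yl]acetate; 3 (4S)-pentadec-1-en-4-ol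
Product: 7 tert-butyl 2-[(4R,6S)-6-[(1E,4S)-4-hydroxypentadec-1-en-1-yl]-2,2-dimethyl-1,3-dioxan-4-yl]acetate
Conditions: 3 (2 equiv), second-generation Hoveyda–Grubbs catalyst (H2IMes)Cl2Ru(=CH-C6H4-2-OiPr) (5 mol%), CH2Cl2, 40 °C
Reagents that add atoms: none
Why: Olefin cross-metathesis: the unhindered alkene of 3 (in excess) initiates and is captured by the slowly homodimerising α-oxygenated vinyl group of 6, forming C12=C13; the geometry is irrelevant because the alkene is hydrogenated next.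

**Step 5**
Reactants: 7 tert-butyl 2-[(4R,6S)-6-[(1E,4S)-4-hydroxypentadec-1-en-1-yl]-2,2-dimethyl-1,3-dioxan-4-yl]acetate
Product: 8 tert-butyl 2-[(4R,6R)-6-[(4S)-4-hydroxypentadecyl]-2,2-dimethyl-1,3-dioxan-4-yl]acetate
Conditions: H2 (1 atm), Pd/C (10 wt%), EtOAc, rt
Reagents that add atoms: none
Why: Heterogeneous catalytic hydrogenation should saturate the disubstituted alkene faster than any hydrogenolysis of the allylic C–O bond in a neutral solvent; no stereocenter is formed or touched.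

**Step 6**
Reactants: 8 tert-butyl 2-[(4R,6R)-6-[(4S)-4-hydroxypentadecyl]-2,2-dimethyl-1,3-dioxan-4-yl]acetate
Product: 9 2-[(4S,6R)-6-[(4S)-4-hydroxypentadecyl]-2,2-dimethyl-1,3-dioxan-4-yl]ethan-1-ol
Conditions: LiAlH4, THF, 0 °C; Fieser work-up
Reagents that add atoms: none
Why: Hydride reduction of the tert-butyl ester to the primary alcohol; the acetonide is stable to the reagent and to the basic work-up.

**Step 7**
Reactants: 9 2-[(4S,6R)-6-[(4S)-4-hydroxypentadecyl]-2,2-dimethyl-1,3-dioxan-4-yl]ethan-1-ol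
Product: 11 (2S)-1-[(4S,6R)-6-[(4S)-4-hydroxypentadecyl]-2,2-dimethyl-1,3-dioxan-4-yl]pent-4-en-2-ol, via dioxanyl acetaldehyde 10 (not isolated)
Conditions: allyl acetate (2 equiv), [Ir(cod)Cl]2 (2.5 mol%), (S)-Cl,MeO-BIPHEP (5 mol%), 4-chloro-3-nitrobenzoic acid (10 mol%), Cs2CO3 (20 mol%), THF, 100 °C, sealed tube
Reagents that add atoms: allyl acetate, CC(=O)OCC=C
Why: Krische allylation again: only the primary alcohol should be dehydrogenated at a useful rate, the β-alkoxy aldehyde 10 is allylated as it forms and so cannot eliminate or epimerise, and the (S)-ligand should override the weak bias of C9 to set the C7 oxygen 1,3-syn to the C9 oxygen.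

**Step 8**
Reactants: 11 (2S)-1-[(4S,6R)-6-[(4S)-4-hydroxypentadecyl]-2,2-dimethyl-1,3-dioxan-4-yl]pent-4-en-2-ol
Product: 12 (4R,6R)-4-[(2S)-2-(tert-butyldimethylsilyloxy)pent-4-en-1-yl]-6-[(4S)-4-(tert-butyldimethylsilyloxy)pentadecyl]-2,2-dimethyl-1,3-dioxane
Conditions: TBSOTf (2.5 equiv), 2,6-lutidine, CH2Cl2, −78 to 0 °C
Reagents that add atoms: tert-butyldimethylsilyl trifluoromethanesulfonate, CC(C)(C)[Si](C)(C)OS(=O)(=O)C(F)(F)F
Why: Silyl ether formation with the silyl triflate and a hindered base protects both secondary hydroxyls in one operation at low temperature, where the acetonide survives.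

**Step 9**
Reactants: 12 (4R,6R)-4-[(2S)-2-(tert-butyldimethylsilyloxy)pent-4-en-1-yl]-6-[(4S)-4-(tert-butyldimethylsilyloxy)pentadecyl]-2,2-dimethyl-1,3-dioxane
Product: 13 (2E,5S)-5-(tert-butyldimethylsilyloxy)-6-[(4R,6R)-6-[(4S)-4-(tert-butyldimethylsilyloxy)pentadecyl]-2,2-dimethyl-1,3-dioxan-4-yl]hex-2-enal
Conditions: crotonaldehyde (5 equiv), second-generation Hoveyda–Grubbs catalyst (H2IMes)Cl2Ru(=CH-C6H4-2-OiPr) (5 mol%), CH2Cl2, 40 °C
Reagents that add atoms: (E)-crotonaldehyde, C/C=C/C=O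
Why: Olefin cross-metathesis of a terminal alkene with an excess of an electron-poor partner should give the E-enal selectively, because the conjugated product re-enters metathesis only slowly.

**Step 10**
Reactants: 13 (2E,5S)-5-(tert-butyldimethylsilyloxy)-6-[(4R,6R)-6-[(4S)-4-(tert-butyldimethylsilyloxy)pentadecyl]-2,2-dimethyl-1,3-dioxan-4-yl]hex-2-enal; 14 (carboxymethyl)triphenylphosphonium bromide
Product: 16 (6S)-6-[(2R)-2-(tert-butyldimethylsilyloxy)-3-[(4R,6R)-6-[(4S)-4-(tert-butyldimethylsilyloxy)pentadecyl]-2,2-dimethyl-1,3-dioxan-4-yl]propyl]-5,6-dihydro-2H-pyran-2-one, via ylide ester aldehyde 15 (not isolated)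
Conditions: 14 (1.5 equiv), NaHCO3 (1.5 equiv), (S)-2-[bis(3,5-bis(trifluoromethyl)phenyl)(trimethylsilyloxy)methyl]pyrrolidine (20 mol%), PhCO2H (20 mol%), CH2Cl2, 0 °C to rt
Reagents that add atoms: none
Why: Proposed new method: the amine condenses with enal 13 to an E-iminium ion, the carboxylate of the betaine formed from 14 adds to C5 (oxa-Michael, making O–C5), enamine hydrolysis releases the β-acyloxy aldehyde whose ester-activated CH2–PPh3 group is now acidic enough for benzoate to give ylide 15, and 15 closes by intramolecular Wittig olefination onto the C3 aldehyde (making C2=C3), a formal [3+3] annulation. The closest known reaction types are iminium-catalysed oxa-Michael additions of oximes and peroxides to enals, amine-catalysed domino Michael/intramolecular Wittig [3+3] annulations of enals to cyclohexenones, and intramolecular Wittig lactonisations of (triphenylphosphoranylidene)acetates of hydroxy carbonyl compounds; new here is a carboxylate as the oxygen nucleophile of the domino. The one ring is closed in the Wittig step by 6-exo-trig attack of ylide carbon C2 on aldehyde carbon C3, and the ring allows only the cis alkene. The new stereocenter C5 is set in the oxa-Michael step by the catalyst: in the s-trans E-iminium ion the bis(aryl)(silyloxy)methyl group of the (S)-pyrrolidine covers one face of C5 and the carboxylate adds to the other, which by this model gives 5S, syn to the C7 silyl ether. The step needs oxygen-before-carbon reactivity and trapping faster than retro-addition: the betaine has no ylide carbon until its carboxylate has become an ester, so no Wittig reaction with 13 itself competes, the ylide is then held six atoms from the aldehyde, and loss of the acyloxy group from the adduct only returns 13 and the betaine. It also needs catalyst over substrate control, which the remote C7 centre, one CH2 away from C5, should allow.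

**Step 11**
Reactants: 16 (6S)-6-[(2R)-2-(tert-butyldimethylsilyloxy)-3-[(4R,6R)-6-[(4S)-4-(tert-butyldimethylsilyloxy)pentadecyl]-2,2-dimethyl-1,3-dioxan-4-yl]propyl]-5,6-dihydro-2H-pyran-2-one
Product: 17 (6S)-6-[(2R,4R,6R,10S)-2,4,6,10-tetrahydroxyhenicosyl]-5,6-dihydro-2H-pyran-2-one
Conditions: HF (48% aq.), MeCN, 0 °C to rt
Reagents that add atoms: none
Why: Acid-mediated global deprotection: aqueous HF should cleave both secondary silyl ethers and hydrolyse the acetonide, while the unsaturated lactone, sensitive to base but tolerant of mild acid, should survive; no stereocenter is touched.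

**Compound list**
1 | dodecan-1-ol | CCCCCCCCCCCCO | starting material
2 | dodecanal | CCCCCCCCCCCC=O | intermediate
3 | (4S)-pentadec-1-en-4-ol | CCCCCCCCCCC[C@H](O)CC=C | intermediate
4 | tert-butyl 2-[(4R,6S)-6-(hydroxymethyl)-2,2-dimethyl-1,3-dioxan-4-yl]acetate | OC[C@@H]1C[C@H](CC(=O)OC(C)(C)C)OC(C)(C)O1 | starting material
5 | tert-butyl 2-[(4R,6S)-6-formyl-2,2-dimethyl-1,3-dioxan-4-yl]acetate | O=C[C@@H]1C[C@H](CC(=O)OC(C)(C)C)OC(C)(C)O1 | intermediate
6 | tert-butyl 2-[(4R,6S)-6-ethenyl-2,2-dimethyl-1,3-dioxan-4-yl]acetate | C=C[C@@H]1C[C@H](CC(=O)OC(C)(C)C)OC(C)(C)O1 | intermediate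
7 | tert-butyl 2-[(4R,6S)-6-[(1E,4S)-4-hydroxypentadec-1-en-1-yl]-2,2-dimethyl-1,3-dioxan-4-yl]acetate | CCCCCCCCCCC[C@H](O)C/C=C/[C@@H]1C[C@H](CC(=O)OC(C)(C)C)OC(C)(C)O1 | intermediate
8 | tert-butyl 2-[(4R,6R)-6-[(4S)-4-hydroxypentadecyl]-2,2-dimethyl-1,3-dioxan-4-yl]acetate | CCCCCCCCCCC[C@H](O)CCC[C@@H]1C[C@H](CC(=O)OC(C)(C)C)OC(C)(C)O1 | intermediate
9 | 2-[(4S,6R)-6-[(4S)-4-hydroxypentadecyl]-2,2-dimethyl-1,3-dioxan-4-yl]ethan-1-ol | CCCCCCCCCCC[C@H](O)CCC[C@@H]1C[C@H](CCO)OC(C)(C)O1 | intermediate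
10 | 2-[(4R,6R)-6-[(4S)-4-hydroxypentadecyl]-2,2-dimethyl-1,3-dioxan-4-yl]acetaldehyde | CCCCCCCCCCC[C@H](O)CCC[C@@H]1C[C@H](CC=O)OC(C)(C)O1 | intermediate
11 | (2S)-1-[(4S,6R)-6-[(4S)-4-hydroxypentadecyl]-2,2-dimethyl-1,3-dioxan-4-yl]pent-4-en-2-ol | CCCCCCCCCCC[C@H](O)CCC[C@@H]1C[C@H](C[C@@H](O)CC=C)OC(C)(C)O1 | intermediate
12 | (4R,6R)-4-[(2S)-2-(tert-butyldimethylsilyloxy)pent-4-en-1-yl]-6-[(4S)-4-(tert-butyldimethylsilyloxy)pentadecyl]-2,2-dimethyl-1,3-dioxane | CCCCCCCCCCC[C@H](O[Si](C)(C)C(C)(C)C)CCC[C@@H]1C[C@H](C[C@@H](O[Si](C)(C)C(C)(C)C)CC=C)OC(C)(C)O1 | intermediate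
13 | (2E,5S)-5-(tert-butyldimethylsilyloxy)-6-[(4R,6R)-6-[(4S)-4-(tert-butyldimethylsilyloxy)pentadecyl]-2,2-dimethyl-1,3-dioxan-4-yl]hex-2-enal | CCCCCCCCCCC[C@H](O[Si](C)(C)C(C)(C)C)CCC[C@@H]1C[C@H](C[C@@H](O[Si](C)(C)C(C)(C)C)C/C=C/C=O)OC(C)(C)O1 | intermediate
14 | (carboxymethyl)triphenylphosphonium bromide | OC(=O)C[P+](c1ccccc1)(c1ccccc1)c1ccccc1.[Br-] | starting material
15 | (3R,5R)-5-(tert-butyldimethylsilyloxy)-6-[(4R,6R)-6-[(4S)-4-(tert-butyldimethylsilyloxy)pentadecyl]-2,2-dimethyl-1,3-dioxan-4-yl]-1-oxohexan-3-yl (triphenyl-λ5-phosphanylidene)acetate | CCCCCCCCCCC[C@H](O[Si](C)(C)C(C)(C)C)CCC[C@@H]1C[C@H](C[C@@H](O[Si](C)(C)C(C)(C)C)C[C@H](CC=O)OC(=O)C=P(c2ccccc2)(c2ccccc2)c2ccccc2)OC(C)(C)O1 | intermediate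
16 | (6S)-6-[(2R)-2-(tert-butyldimethylsilyloxy)-3-[(4R,6R)-6-[(4S)-4-(tert-butyldimethylsilyloxy)pentadecyl]-2,2-dimethyl-1,3-dioxan-4-yl]propyl]-5,6-dihydro-2H-pyran-2-one | CCCCCCCCCCC[C@H](O[Si](C)(C)C(C)(C)C)CCC[C@@H]1C[C@H](C[C@@H](O[Si](C)(C)C(C)(C)C)C[C@@H]2CC=CC(=O)O2)OC(C)(C)O1 | intermediate
17 | (6S)-6-[(2R,4R,6R,10S)-2,4,6,10-tetrahydroxyhenicosyl]-5,6-dihydro-2H-pyran-2-one | CCCCCCCCCCC[C@H](O)CCC[C@@H](O)C[C@@H](O)C[C@@H](O)C[C@@H]1CC=CC(=O)O1 | target

**Step count and risks**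
Total: 11 steps. Longest linear sequence: 10 steps (4 to 17, steps 2–11); step 1 is the one-step branch.

Steps most likely to fail:

1. Step 10 (proposed new method). The oxa-Michael adduct may revert faster than the Wittig closure traps it, giving low conversion; reversible addition may erode facial selectivity at C5; and the δ-silyloxy enal may lose silanol through its dienamine. The fallback uses known chemistry, sets out from 12 and returns at 16. Ozonolysis of 12 (O3, CH2Cl2/MeOH, −78 °C; PPh3) gives the β-silyloxy aldehyde (3R)-3-(tert-butyldimethylsilyloxy)-4-[(4R,6R)-6-[(4S)-4-(tert-butyldimethylsilyloxy)pentadecyl]-2,2-dimethyl-1,3-dioxan-4-yl]butanal F1. Iridium-catalysed allylation from the aldehyde oxidation level, with the catalyst and ligand hand of step 7 (allyl acetate, i-PrOH as reductant), should give the homoallylic alcohol (2S,4S)-2-(tert-butyldimethylsilyloxy)-1-[(4R,6R)-6-[(4S)-4-(tert-butyldimethylsilyloxy)pentadecyl]-2,2-dimethyl-1,3-dioxan-4-yl]hept-6-en-4-ol F2; the C5 oxygen should be syn to the C7 oxygen because the chain grows in the same direction as in step 7. Acylation (acryloyl chloride, Et3N, DMAP, CH2Cl2, 0 °C) gives the acrylate (4S,6R)-6-(tert-butyldimethylsilyloxy)-7-[(4R,6R)-6-[(4S)-4-(tert-butyldimethylsilyloxy)pentadecyl]-2,2-dimethyl-1,3-dioxan-4-yl]hept-1-en-4-yl prop-2-enoate F3. Ring-closing metathesis (second-generation Grubbs catalyst (H2IMes)(PCy3)Cl2Ru=CHPh, CH2Cl2, 40 °C) closes C2=C3 and gives 16.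

2. Step 7. Catalyst control may not override the C9 centre, giving a mixture at C7, and the C15 carbinol may be dehydrogenated at 100 °C. The fallback sets out from 9 and returns at 11. Primary-selective oxidation of 9 (TEMPO, PhI(OAc)2, CH2Cl2) lets aldehyde 10 be isolated. Stoichiometric, reagent-controlled allylboration at −78 °C follows, with the antipode of Ipc2B(allyl) that adds to the Si face of the aldehyde (Et2O; then NaOH, H2O2), and should give 11. This path makes no compound outside the list (F0).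

3. Step 4. Productive metathesis at the hindered, α-oxygenated vinyl group may be slow, so that homodimerisation of 3 and ruthenium hydride-mediated olefin migration take over. The fallback sets out from 3 and 5 and returns at 7, replacing metathesis by a Julia–Kocienski olefination.
   - Silylation of 3 (TBSCl, imidazole, DMF) gives tert-butyldimethyl{[(4S)-pentadec-1-en-4-yl]oxy}silane F4.
   - Ozonolysis with reductive work-up (O3, CH2Cl2/MeOH, −78 °C; NaBH4) gives (3S)-3-(tert-butyldimethylsilyloxy)tetradecan-1-ol F5.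
   - Mitsunobu thioetherification (1-phenyl-1H-tetrazole-5-thiol, PPh3, DIAD, THF) gives the sulfide 5-{[(3S)-3-(tert-butyldimethylsilyloxy)tetradecyl]sulfanyl}-1-phenyl-1H-tetrazole F6.
   - Oxidation ((NH4)6Mo7O24, H2O2, EtOH) gives the sulfone 5-{[(3S)-3-(tert-butyldimethylsilyloxy)tetradecyl]sulfonyl}-1-phenyl-1H-tetrazole F7.
   - Metalation of F7 (KHMDS, DME, −60 °C) and addition of aldehyde 5 should give the E-alkene tert-butyl 2-[(4R,6S)-6-[(1E,4S)-4-(tert-butyldimethylsilyloxy)pentadec-1-en-1-yl]-2,2-dimethyl-1,3-dioxan-4-yl]acetate F8.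
   - TBAF (THF, rt) removes the silyl group and returns 7.

**Further compounds**
F1 | step 10 | (3R)-3-(tert-butyldimethylsilyloxy)-4-[(4R,6R)-6-[(4S)-4-(tert-butyldimethylsilyloxy)pentadecyl]-2,2-dimethyl-1,3-dioxan-4-yl]butanal | CCCCCCCCCCC[C@H](O[Si](C)(C)C(C)(C)C)CCC[C@@H]1C[C@H](C[C@@H](O[Si](C)(C)C(C)(C)C)CC=O)OC(C)(C)O1
F2 | step 10 | (2S,4S)-2-(tert-butyldimethylsilyloxy)-1-[(4R,6R)-6-[(4S)-4-(tert-butyldimethylsilyloxy)pentadecyl]-2,2-dimethyl-1,3-dioxan-4-yl]hept-6-en-4-ol | CCCCCCCCCCC[C@H](O[Si](C)(C)C(C)(C)C)CCC[C@@H]1C[C@H](C[C@@H](O[Si](C)(C)C(C)(C)C)C[C@@H](O)CC=C)OC(C)(C)O1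
F3 | step 10 | (4S,6R)-6-(tert-butyldimethylsilyloxy)-7-[(4R,6R)-6-[(4S)-4-(tert-butyldimethylsilyloxy)pentadecyl]-2,2-dimethyl-1,3-dioxan-4-yl]hept-1-en-4-yl prop-2-enoate | CCCCCCCCCCC[C@H](O[Si](C)(C)C(C)(C)C)CCC[C@@H]1C[C@H](C[C@@H](O[Si](C)(C)C(C)(C)C)C[C@@H](OC(=O)C=C)CC=C)OC(C)(C)O1
F0 | step 7 | none | none
F4 | step 4 | tert-butyldimethyl{[(4S)-pentadec-1-en-4-yl]oxy}silane | CCCCCCCCCCC[C@H](O[Si](C)(C)C(C)(C)C)CC=C
F5 | step 4 | (3S)-3-(tert-butyldimethylsilyloxy)tetradecan-1-ol | CCCCCCCCCCC[C@H](O[Si](C)(C)C(C)(C)C)CCO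
F6 | step 4 | 5-{[(3S)-3-(tert-butyldimethylsilyloxy)tetradecyl]sulfanyl}-1-phenyl-1H-tetrazole | CCCCCCCCCCC[C@H](O[Si](C)(C)C(C)(C)C)CCSc1nnnn1-c1ccccc1
F7 | step 4 | 5-{[(3S)-3-(tert-butyldimethylsilyloxy)tetradecyl]sulfonyl}-1-phenyl-1H-tetrazole | CCCCCCCCCCC[C@H](O[Si](C)(C)C(C)(C)C)CCS(=O)(=O)c1nnnn1-c1ccccc1
F8 | step 4 | tert-butyl 2-[(4R,6S)-6-[(1E,4S)-4-(tert-butyldimethylsilyloxy)pentadec-1-en-1-yl]-2,2-dimethyl-1,3-dioxan-4-yl]acetate | CCCCCCCCCCC[C@H](O[Si](C)(C)C(C)(C)C)C/C=C/[C@@H]1C[C@H](CC(=O)OC(C)(C)C)OC(C)(C)O1
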